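**Retrosynthetic overview**

1. Target 25 ⇐ acylations, desilylation, α‑methylenation, cis‑selective 1,4‑reduction and C2 oxidation of the bicyclic dienyl dihydrofuran 15.
2. Enabling feature (cyclohepta[b]furan‑2‑one numbering: O1, C2=O, C3=CH2, C3a, C4H=C5(CH3), C6, C7, C8, C8a): the ring olefin C4=C5 is bonded to the ring‑fusion carbon C3a, which is the lactone β‑carbon. C3–C3a–C4=C5 is therefore a latent 1,3‑diene C3=C3a–C4=C5 spanning both rings, the retron of an ene–yne–ene metathesis with C3a and C4 as the alkyne carbons.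
3. 15 ⇐ acyclic dienyne 14 (allyl propargyl ether plus isopropenyl group): one metathesis cascade closes the five‑membered O‑ring first (C3=C3a) and the seven‑membered ring last, by forming C4=C5.
4. 14 ⇐ δ‑lactone 10, a temporary six‑membered ring (O–C8a–C8–C7–C6–C5, absent from the target). It relays the purchased C7 methyl stereocenter to C6 (trans aldol) and to the side‑chain carbinol C1′ (chelation‑controlled reduction); C8a comes from a Noyori transfer hydrogenation; the lactone C=O becomes the isopropenyl carbon C5.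
5. 10 ⇐ methyl hydrogen (R)‑3‑methylglutarate 1, ethynyltrimethylsilane and aldehyde 6.

Key step: step 10

Remark: 1, 6 and 23 are taken as purchasable; CIP descriptors change along the route where substituent priorities change, although no stereocenter is inverted.

**Route**

Step 1
Reactants: 1 methyl hydrogen (R)-3-methylglutarate
Product: 3 methyl (3R)-3-methyl-5-oxo-7-(trimethylsilyl)hept-6-ynoate, via acid chloride 2 (not isolated)
Conditions: (COCl)2, DMF (cat.), CH2Cl2, 0 °C → rt, concentrate; then HC≡CSiMe3, PdCl2(PPh3)2 (2 mol %), CuI (4 mol %), Et3N, THF, rt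
Reagents that add atoms: ethynyltrimethylsilane, C#C[Si](C)(C)C
Why: Acid chloride formation followed by an acyl Sonogashira coupling should turn the free acid into the silyl ynone, while the methyl ester and the non‑enolisable β‑stereocenter are untouched.

Step 2
Reactants: 3 methyl (3R)-3-methyl-5-oxo-7-(trimethylsilyl)hept-6-ynoate
Product: 5 (4R,6R)-4-methyl-6-[(trimethylsilyl)ethynyl]oxan-2-one, via hydroxy ester 4 (not isolated)
Conditions: Ru[(R,R)-TsNCH(Ph)CH(Ph)NH](p-cymene) (1 mol %), i-PrOH, rt; then PPTS (cat.), toluene, 80 °C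
Reagents that add atoms: none
Why: Noyori asymmetric transfer hydrogenation of the ynone should set the (R)‑propargylic carbinol under catalyst control (the alkyne takes the place of the aryl group of the standard model), and acid‑catalysed lactonisation of the δ‑hydroxy ester then gives the cis‑4,6‑disubstituted δ‑lactone.

Step 3
Reactants: 5 (4R,6R)-4-methyl-6-[(trimethylsilyl)ethynyl]oxan-2-one; 6 3-[(tert-butyldimethylsilyl)oxy]propanal
Product: 7 (3R,4R,6R)-3-[3-[(tert-butyldimethylsilyl)oxy]-1-hydroxypropyl]-4-methyl-6-[(trimethylsilyl)ethynyl]oxan-2-one (carbinol epimers)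
Conditions: LiN(i-Pr)2, THF, −78 °C; then 6, −78 °C; then aq. NH4Cl
Reagents that add atoms: none
Why: In this lithium enolate aldol addition the aldehyde should approach the half‑chair lactone enolate anti to the C4 methyl group, which sets C3 trans to it by substrate control; the carbinol center is left uncontrolled because step 4 erases it.

Step 4
Reactants: 7 aldol adduct (carbinol epimers)
Product: 8 (3R,4R,6R)-3-[3-[(tert-butyldimethylsilyl)oxy]propanoyl]-4-methyl-6-[(trimethylsilyl)ethynyl]oxan-2-one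
Conditions: Dess–Martin periodinane, CH2Cl2, rt
Reagents that add atoms: none
Why: Dess–Martin oxidation should converge both carbinol epimers on one β‑keto lactone whose acyl group sits equatorial, trans to the methyl group, under thermodynamic control.

Step 5
Reactants: 8 β-keto lactone
Product: 9 (3R,4R,6R)-3-[(1S)-3-[(tert-butyldimethylsilyl)oxy]-1-hydroxypropyl]-4-methyl-6-[(trimethylsilyl)ethynyl]oxan-2-one
Conditions: Zn(BH4)2, Et2O, −20 °C; then aq. NH4Cl
Reagents that add atoms: none
Why: Chelation‑controlled reduction of an α‑substituted β‑keto ester (zinc bridging the ketone and lactone carbonyl oxygens, hydride arriving on the face of the C3–H and away from ring C4) should give the syn β‑hydroxy lactone, i.e. the (S)‑carbinol.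

Step 6
Reactants: 9 β-hydroxy lactone
Product: 10 (3R,4R,6R)-3-[(1S)-1,3-bis[(tert-butyldimethylsilyl)oxy]propyl]-4-methyl-6-[(trimethylsilyl)ethynyl]oxan-2-one
Conditions: TBSOTf, 2,6-lutidine, CH2Cl2, −78 → 0 °C
Reagents that add atoms: tert-butyldimethylsilyl triflate, CC(C)(C)[Si](C)(C)OS(=O)(=O)C(F)(F)F
Why: Silyl ether formation with the triflate and a hindered base is the standard way to protect a hindered secondary alcohol without touching the lactone.

Step 7
Reactants: 10 bis-silyl lactone
Product: 11 (3R,4R,6R)-3-[(1S)-1,3-bis[(tert-butyldimethylsilyl)oxy]propyl]-2,4-dimethyl-6-[(trimethylsilyl)ethynyl]oxan-2-ol (hemiketal anomers, ring–chain tautomer of the δ-hydroxy methyl ketone)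
Conditions: MeLi (1.1 equiv), THF, −78 °C; then aq. NH4Cl
Reagents that add atoms: methyllithium, [Li]C
Why: Mono‑addition of an organolithium to a δ‑lactone should stop at the methyl ketone level because the tetrahedral lithium hemiketal persists at −78 °C.

Step 8
Reactants: 11 methyl hemiketal
Product: 12 (3R,5R,6S,7S)-7,9-bis[(tert-butyldimethylsilyl)oxy]-5-methyl-6-(prop-1-en-2-yl)-1-(trimethylsilyl)non-1-yn-3-ol
Conditions: Ph3PCH3Br, n-BuLi, THF, 0 °C; then 11, 0 °C → rt
Reagents that add atoms: methylenetriphenylphosphorane, C=P(c1ccccc1)(c1ccccc1)c1ccccc1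
Why: Wittig methylenation of the ring‑opened keto alkoxide should install the isopropenyl group and free the propargylic alcohol, the ylide adding to the ketone faster than it enolises the hindered α‑stereocenter.

Step 9
Reactants: 12 propargylic alcohol
Product: 14 (3R,5R,6S,7S)-7,9-bis[(tert-butyldimethylsilyl)oxy]-5-methyl-3-(prop-2-en-1-yloxy)-6-(prop-1-en-2-yl)non-1-yne, via silylalkyne allyl ether 13 (not isolated)
Conditions: NaH, allyl bromide, n-Bu4NI (cat.), THF/DMF, 0 °C → rt; then K2CO3, MeOH, rt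
Reagents that add atoms: allyl bromide, C=CCBr
Why: Williamson etherification of the propargylic alkoxide followed by carbonate‑mediated methanolysis of the alkynyl C–Si bond should give the terminal‑alkyne allyl ether needed for metathesis; no epimerisable center remains.

Step 10
Reactants: 14 dienyne
Product: 15 (6S,7R,8aR)-6-[(1S)-1,3-bis[(tert-butyldimethylsilyl)oxy]propyl]-5,7-dimethyl-6,7,8,8a-tetrahydro-2H-cyclohepta[b]furan
Conditions: second-generation Grubbs catalyst RuCl2(=CHPh)(H2IMes)(PCy3) (10 mol %), CH2Cl2 (2 mM), 40 °C, argon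
Reagents that add atoms: none
Why: The ruthenium alkylidene should initiate at the monosubstituted allyl ether olefin, add across the alkyne through a ruthenacyclobutene to close the 2,5‑dihydrofuran and leave a conjugated vinylcarbene on the former terminal alkyne carbon, and this carbene should then undergo ring‑closing metathesis with the isopropenyl group, forming C4=C5 and releasing ethylene. The closest known reaction type is the tandem ene–yne–ene (dienyne) ring‑closing metathesis that turns acyclic dienynes branched at the propargylic carbon into fused bicyclic 1,3‑dienes, five–seven systems included. The five‑membered ring closes in the exo mode of a 1,6‑enyne; the seven‑membered ring closes last by alkylidene–olefin metathesis onto a 1,1‑disubstituted alkene, which gives the trisubstituted ring olefin. No stereocenter is created: the four existing centers lie outside the reacting carbons and are carried through, and the planar ring‑fusion carbon C3a is left for face‑selective reduction in step 12. The step needs site‑selective initiation, exo enyne closure and intramolecular capture of the vinylcarbene: the allyl ether is the only monosubstituted olefin, the 1,6‑relationship of ene and yne favours the five‑membered closure, and high dilution with the seven‑atom tether makes the isopropenyl group the only partner left for the carbene.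

Step 11
Reactants: 15 bicyclic dienyl dihydrofuran
Product: 16 (6S,7R,8aR)-6-[(1S)-1,3-bis[(tert-butyldimethylsilyl)oxy]propyl]-5,7-dimethyl-6,7,8,8a-tetrahydro-2H-cyclohepta[b]furan-2-one
Conditions: CrO3, 3,5-dimethylpyrazole, CH2Cl2, −20 °C
Reagents that add atoms: chromium trioxide, O=[Cr](=O)=O
Why: Allylic C–H oxidation with the CrO3–dimethylpyrazole complex should convert the ring O–CH2 group, the only secondary position that is both allylic and α to oxygen, into the butenolide carbonyl.

Step 12
Reactants: 16 dienyl butenolide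
Product: 17 (3aS,6S,7R,8aR)-6-[(1S)-1,3-bis[(tert-butyldimethylsilyl)oxy]propyl]-5,7-dimethyl-3,3a,6,7,8,8a-hexahydro-2H-cyclohepta[b]furan-2-one
Conditions: Cu(OAc)2·H2O (5 mol %), 1,2-bis(diphenylphosphino)benzene (5 mol %), (EtO)2MeSiH, t-BuOH, toluene, 0 °C → rt
Reagents that add atoms: none
Why: Copper hydride conjugate reduction, which reduces β,β‑disubstituted butenolides and 2,4‑dienoates in the 1,4 sense, should deliver hydride to C3a from the convex face that carries H‑8a, away from the C8–C7 bridge of the seven‑membered ring, and so set the cis ring fusion by substrate control.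

Step 13
Reactants: 17 cis-fused lactone
Product: 20 (3aR,6S,7R,8aR)-6-[(1S)-1,3-bis[(tert-butyldimethylsilyl)oxy]propyl]-5,7-dimethyl-3-methylidene-3,3a,6,7,8,8a-hexahydro-2H-cyclohepta[b]furan-2-one, via Mannich base 18 (not isolated), via ammonium iodide 19 (not isolated)
Conditions: LiN(i-Pr)2, THF, −78 °C; CH2=NMe2+ I−, −78 °C → rt; then MeI, MeOH, rt; then aq. NaHCO3, CH2Cl2
Reagents that add atoms: Eschenmoser's salt, C=[N+](C)C.[I-]
Why: Mannich reaction of the lactone enolate with Eschenmoser's salt, quaternisation and elimination under weak base should give the exocyclic methylene without isomerisation to the endocyclic butenolide.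

Step 14
Reactants: 20 bis-silyl α-methylene lactone
Product: 21 (3aR,6S,7R,8aR)-6-[(1S)-1,3-dihydroxypropyl]-5,7-dimethyl-3-methylidene-3,3a,6,7,8,8a-hexahydro-2H-cyclohepta[b]furan-2-one
Conditions: HF·pyridine, pyridine, THF, 0 °C → rt
Reagents that add atoms: none
Why: Fluoride cleavage of both silyl ethers under buffered, non‑basic conditions should spare the base‑sensitive α‑methylene lactone.

Step 15
Reactants: 21 diol
Product: 22 (3aR,6S,7R,8aR)-6-[(1S)-3-acetoxy-1-hydroxypropyl]-5,7-dimethyl-3-methylidene-3,3a,6,7,8,8a-hexahydro-2H-cyclohepta[b]furan-2-one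
Conditions: AcCl (1.1 equiv), 2,4,6-collidine, CH2Cl2, −78 °C
Reagents that add atoms: acetyl chloride, CC(Cl)=O
Why: Acylation with acetyl chloride and a hindered pyridine base at low temperature should select the primary hydroxyl over the hindered secondary one.

Step 16
Reactants: 22 hydroxy acetate; 23 angelic acid
Product: 25 (3aR,6S,7R,8aR)-6-[(1S)-3-acetoxy-1-[(2Z)-2-methylbut-2-enoyloxy]propyl]-5,7-dimethyl-3-methylidene-3,3a,6,7,8,8a-hexahydro-2H-cyclohepta[b]furan-2-one, via mixed anhydride 24 (not isolated)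
Conditions: 23, 2,4,6-trichlorobenzoyl chloride, Et3N, toluene, rt; then 22, toluene, 80 °C
Reagents that add atoms: none
Why: Yamaguchi‑type esterification through the mixed anhydride, run without a nucleophilic catalyst, should acylate the hindered secondary alcohol while keeping the Z geometry of the angelate.

**Compound list**

1 | methyl hydrogen (R)-3-methylglutarate [(3R)-5-methoxy-3-methyl-5-oxopentanoic acid] | OC(=O)C[C@@H](C)CC(=O)OC | starting material
2 | methyl (3S)-5-chloro-3-methyl-5-oxopentanoate (acid chloride of 1) | ClC(=O)C[C@@H](C)CC(=O)OC | intermediate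
3 | methyl (3R)-3-methyl-5-oxo-7-(trimethylsilyl)hept-6-ynoate | C[Si](C)(C)C#CC(=O)C[C@@H](C)CC(=O)OC | intermediate
4 | methyl (3R,5R)-5-hydroxy-3-methyl-7-(trimethylsilyl)hept-6-ynoate | C[Si](C)(C)C#C[C@H](O)C[C@@H](C)CC(=O)OC | intermediate
5 | (4R,6R)-4-methyl-6-[(trimethylsilyl)ethynyl]oxan-2-one (cis) | C[Si](C)(C)C#C[C@H]1C[C@@H](C)CC(=O)O1 | intermediate
6 | 3-[(tert-butyldimethylsilyl)oxy]propanal | CC(C)(C)[Si](C)(C)OCCC=O | starting material
7 | (3R,4R,6R)-3-[3-[(tert-butyldimethylsilyl)oxy]-1-hydroxypropyl]-4-methyl-6-[(trimethylsilyl)ethynyl]oxan-2-one (carbinol epimers) | C[Si](C)(C)C#C[C@H]1C[C@@H](C)[C@H](C(O)CCO[Si](C)(C)C(C)(C)C)C(=O)O1 | intermediate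
8 | (3R,4R,6R)-3-[3-[(tert-butyldimethylsilyl)oxy]propanoyl]-4-methyl-6-[(trimethylsilyl)ethynyl]oxan-2-one | C[Si](C)(C)C#C[C@H]1C[C@@H](C)[C@H](C(=O)CCO[Si](C)(C)C(C)(C)C)C(=O)O1 | intermediate
9 | (3R,4R,6R)-3-[(1S)-3-[(tert-butyldimethylsilyl)oxy]-1-hydroxypropyl]-4-methyl-6-[(trimethylsilyl)ethynyl]oxan-2-one | C[Si](C)(C)C#C[C@H]1C[C@@H](C)[C@H]([C@H](CCO[Si](C)(C)C(C)(C)C)O)C(=O)O1 | intermediate
10 | (3R,4R,6R)-3-[(1S)-1,3-bis[(tert-butyldimethylsilyl)oxy]propyl]-4-methyl-6-[(trimethylsilyl)ethynyl]oxan-2-one | C[Si](C)(C)C#C[C@H]1C[C@@H](C)[C@H]([C@H](CCO[Si](C)(C)C(C)(C)C)O[Si](C)(C)C(C)(C)C)C(=O)O1 | intermediate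
11 | (3R,4R,6R)-3-[(1S)-1,3-bis[(tert-butyldimethylsilyl)oxy]propyl]-2,4-dimethyl-6-[(trimethylsilyl)ethynyl]oxan-2-ol (hemiketal anomers) | C[Si](C)(C)C#C[C@H]1C[C@@H](C)[C@H]([C@H](CCO[Si](C)(C)C(C)(C)C)O[Si](C)(C)C(C)(C)C)C(C)(O)O1 | intermediate
12 | (3R,5R,6S,7S)-7,9-bis[(tert-butyldimethylsilyl)oxy]-5-methyl-6-(prop-1-en-2-yl)-1-(trimethylsilyl)non-1-yn-3-ol | C[Si](C)(C)C#C[C@H](O)C[C@@H](C)[C@H]([C@H](CCO[Si](C)(C)C(C)(C)C)O[Si](C)(C)C(C)(C)C)C(C)=C | intermediate
13 | [(3R,5R,6S,7S)-7,9-bis[(tert-butyldimethylsilyl)oxy]-5-methyl-3-(prop-2-en-1-yloxy)-6-(prop-1-en-2-yl)non-1-yn-1-yl]trimethylsilane | C=CCO[C@@H](C#C[Si](C)(C)C)C[C@@H](C)[C@H]([C@H](CCO[Si](C)(C)C(C)(C)C)O[Si](C)(C)C(C)(C)C)C(C)=C | intermediate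
14 | (3R,5R,6S,7S)-7,9-bis[(tert-butyldimethylsilyl)oxy]-5-methyl-3-(prop-2-en-1-yloxy)-6-(prop-1-en-2-yl)non-1-yne | C=CCO[C@@H](C#C)C[C@@H](C)[C@H]([C@H](CCO[Si](C)(C)C(C)(C)C)O[Si](C)(C)C(C)(C)C)C(C)=C | intermediate
15 | (6S,7R,8aR)-6-[(1S)-1,3-bis[(tert-butyldimethylsilyl)oxy]propyl]-5,7-dimethyl-6,7,8,8a-tetrahydro-2H-cyclohepta[b]furan | O1CC=C2C=C(C)[C@@H]([C@H](CCO[Si](C)(C)C(C)(C)C)O[Si](C)(C)C(C)(C)C)[C@H](C)C[C@@H]12 | intermediate
16 | (6S,7R,8aR)-6-[(1S)-1,3-bis[(tert-butyldimethylsilyl)oxy]propyl]-5,7-dimethyl-6,7,8,8a-tetrahydro-2H-cyclohepta[b]furan-2-one | O=C1C=C2C=C(C)[C@@H]([C@H](CCO[Si](C)(C)C(C)(C)C)O[Si](C)(C)C(C)(C)C)[C@H](C)C[C@H]2O1 | intermediate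
17 | (3aS,6S,7R,8aR)-6-[(1S)-1,3-bis[(tert-butyldimethylsilyl)oxy]propyl]-5,7-dimethyl-3,3a,6,7,8,8a-hexahydro-2H-cyclohepta[b]furan-2-one (cis-fused) | O=C1C[C@H]2C=C(C)[C@@H]([C@H](CCO[Si](C)(C)C(C)(C)C)O[Si](C)(C)C(C)(C)C)[C@H](C)C[C@H]2O1 | intermediate
18 | 3-[(dimethylamino)methyl] derivative of 17 (Mannich base, C3 epimers) | CN(C)CC1C(=O)O[C@@H]2C[C@@H](C)[C@H]([C@H](CCO[Si](C)(C)C(C)(C)C)O[Si](C)(C)C(C)(C)C)C(C)=C[C@H]12 | intermediate
19 | 3-[(trimethylammonio)methyl] derivative of 17, iodide | C[N+](C)(C)CC1C(=O)O[C@@H]2C[C@@H](C)[C@H]([C@H](CCO[Si](C)(C)C(C)(C)C)O[Si](C)(C)C(C)(C)C)C(C)=C[C@H]12.[I-] | intermediate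
20 | (3aR,6S,7R,8aR)-6-[(1S)-1,3-bis[(tert-butyldimethylsilyl)oxy]propyl]-5,7-dimethyl-3-methylidene-3,3a,6,7,8,8a-hexahydro-2H-cyclohepta[b]furan-2-one | C=C1C(=O)O[C@@H]2C[C@@H](C)[C@H]([C@H](CCO[Si](C)(C)C(C)(C)C)O[Si](C)(C)C(C)(C)C)C(C)=C[C@H]12 | intermediate
21 | (3aR,6S,7R,8aR)-6-[(1S)-1,3-dihydroxypropyl]-5,7-dimethyl-3-methylidene-3,3a,6,7,8,8a-hexahydro-2H-cyclohepta[b]furan-2-one | C=C1C(=O)O[C@@H]2C[C@@H](C)[C@H]([C@H](CCO)O)C(C)=C[C@H]12 | intermediate
22 | (3aR,6S,7R,8aR)-6-[(1S)-3-acetoxy-1-hydroxypropyl]-5,7-dimethyl-3-methylidene-3,3a,6,7,8,8a-hexahydro-2H-cyclohepta[b]furan-2-one | C=C1C(=O)O[C@@H]2C[C@@H](C)[C@H]([C@H](CCOC(C)=O)O)C(C)=C[C@H]12 | intermediate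
23 | angelic acid [(2Z)-2-methylbut-2-enoic acid] | C/C=C(/C)C(=O)O | starting material
24 | (2Z)-2-methylbut-2-enoic 2,4,6-trichlorobenzoic anhydride | C/C=C(/C)C(=O)OC(=O)c1c(Cl)cc(Cl)cc1Cl | intermediate
25 | (3aR,6S,7R,8aR)-6-[(1S)-3-acetoxy-1-[(2Z)-2-methylbut-2-enoyloxy]propyl]-5,7-dimethyl-3-methylidene-3,3a,6,7,8,8a-hexahydro-2H-cyclohepta[b]furan-2-one | C=C1C(=O)O[C@@H]2C[C@@H](C)[C@H]([C@H](CCOC(C)=O)OC(=O)/C(C)=C\C)C(C)=C[C@H]12 | target

**Step count and risks**

Total steps: 16. Longest linear sequence: 16 steps (1 → 25).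

Steps most likely to fail:

Step 10 (metathesis cascade). The cascade may stall after the first ring closure, because the vinylcarbene has to capture a hindered 1,1‑disubstituted olefin next to a branched carbon, and the open intermediate may oligomerise instead. The fallback separates the two ring closures. It sets out from 14: under ethylene (1 atm) with the second‑generation Grubbs catalyst in CH2Cl2 at room temperature, ethylene should intercept the vinylcarbene and release the monocyclic triene (2R)-2-[(2R,3S,4S)-4,6-bis[(tert-butyldimethylsilyl)oxy]-2-methyl-3-(prop-1-en-2-yl)hexyl]-3-ethenyl-2,5-dihydrofuran F1 (enyne metathesis under ethylene). The seven‑membered ring is then closed in a separate diene ring‑closing metathesis with the second‑generation Hoveyda–Grubbs catalyst RuCl2(H2IMes)(=CH-C6H4-2-O-i-Pr) in toluene at 80–110 °C, at high dilution with argon sparging. The fallback comes back to the route at 15.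

Step 11 (allylic oxidation). The dihydrofuran may aromatise to a furan, which would destroy the C8a stereocenter, or be oxidised at the tertiary allylic C8a–H instead of the CH2 group. The fallback carries the lactone oxidation level through the metathesis as an acetal. It sets out from 12: K2CO3 in MeOH should give the desilylated propargylic alcohol (3R,5R,6S,7S)-7,9-bis[(tert-butyldimethylsilyl)oxy]-5-methyl-6-(prop-1-en-2-yl)non-1-yn-3-ol F2. Transacetalisation with acrolein diethyl acetal (PPTS, toluene, removal of ethanol) should give the mixed acetal (3R,5R,6S,7S)-7,9-bis[(tert-butyldimethylsilyl)oxy]-3-[(1-ethoxyprop-2-en-1-yl)oxy]-5-methyl-6-(prop-1-en-2-yl)non-1-yne F3 as an inconsequential mixture of acetal epimers. The same ene–yne–ene cascade (second‑generation Grubbs catalyst, CH2Cl2, 40 °C) should give (6S,7R,8aR)-6-[(1S)-1,3-bis[(tert-butyldimethylsilyl)oxy]propyl]-2-ethoxy-5,7-dimethyl-6,7,8,8a-tetrahydro-2H-cyclohepta[b]furan F4. Oxidation of this allylic acetal with buffered pyridinium chlorochromate [C5H5NH][CrO3Cl] (NaOAc, CH2Cl2) should give the butenolide. The fallback comes back to the route at 16.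

Step 12 (conjugate reduction). Hydride may be delivered to the δ‑carbon C5 (1,6‑reduction, which moves the ring olefin) or to the concave face of C3a (trans ring fusion). The fallback replaces hydride conjugate addition by carbonyl‑directed homogeneous hydrogenation. It sets out from 16: Ru(OAc)2(BINAP) under H2 (50–100 atm) in MeOH/CH2Cl2, a catalyst known to hydrogenate β‑substituted butenolides while leaving non‑coordinating trisubstituted olefins alone, should add H2 syn across C3=C3a through two‑point binding of the olefin and the lactone carbonyl, so that 1,6‑addition is not possible. The antipode of the ligand is chosen to reinforce the convex‑face preference. The fallback comes back to the route at 17 and makes no new compound F0.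

Further compounds
F1 | step 10 | (2R)-2-[(2R,3S,4S)-4,6-bis[(tert-butyldimethylsilyl)oxy]-2-methyl-3-(prop-1-en-2-yl)hexyl]-3-ethenyl-2,5-dihydrofuran | C=CC1=CCO[C@@H]1C[C@@H](C)[C@H]([C@H](CCO[Si](C)(C)C(C)(C)C)O[Si](C)(C)C(C)(C)C)C(C)=C
F2 | step 11 | (3R,5R,6S,7S)-7,9-bis[(tert-butyldimethylsilyl)oxy]-5-methyl-6-(prop-1-en-2-yl)non-1-yn-3-ol | C#C[C@H](O)C[C@@H](C)[C@H]([C@H](CCO[Si](C)(C)C(C)(C)C)O[Si](C)(C)C(C)(C)C)C(C)=C
F3 | step 11 | (3R,5R,6S,7S)-7,9-bis[(tert-butyldimethylsilyl)oxy]-3-[(1-ethoxyprop-2-en-1-yl)oxy]-5-methyl-6-(prop-1-en-2-yl)non-1-yne (acetal epimers) | C=CC(OCC)O[C@@H](C#C)C[C@@H](C)[C@H]([C@H](CCO[Si](C)(C)C(C)(C)C)O[Si](C)(C)C(C)(C)C)C(C)=C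
F4 | step 11 | (6S,7R,8aR)-6-[(1S)-1,3-bis[(tert-butyldimethylsilyl)oxy]propyl]-2-ethoxy-5,7-dimethyl-6,7,8,8a-tetrahydro-2H-cyclohepta[b]furan (acetal epimers) | CCOC1C=C2C=C(C)[C@@H]([C@H](CCO[Si](C)(C)C(C)(C)C)O[Si](C)(C)C(C)(C)C)[C@H](C)C[C@H]2O1
F0 | step 12 | none | none
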